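## Structural features

The target is a bicyclo[3.2.1]octane in which a five-membered ring (C1, C7, C6, C5, C8) and a six-membered ring (C1, C2, C3, C4, C5, C8) share the C1–C8–C5 unit. C1 is the allyl-bearing bridgehead, C5 the methoxy-bearing bridgehead and C8 the acetoxy one-carbon bridge. Five of the six stereocentres are contiguous around the five-membered ring (C5, C6, C7, C1, C8). The aryl group on C6 is endo (turned toward the C2–C4 bridge) and trans to the exo methyl on C7, and the C8 acetate lies on the side of the C2–C4 bridge. The sixth centre, the methoxy-bearing C3, is insulated by the C2 methylene and sits on the face of the six-membered ring turned toward the C6–C7 bridge. Fragile points are the epimerisable alpha-methoxy ketone (C3/C4), the tertiary alpha-ketol at C5 before it is etherified, the electron-rich arene, and the terminal allyl alkene, which rules out late hydroboration, ozonolysis and hydrogenation. The real difficulty is the crowded C5–C6–C7–C1–C8 array with two fully substituted bridgeheads, plus the remote C3 centre, which no ring neighbour can control before the bicycle exists. The key step exploits the fact that the C4 carbonyl and the oxygenated C5 are direct neighbours in the six-membered ring: this alpha-ketol can be read backwards as a C4 acyl anion equivalent joined to a C5 carbonyl embedded in the five-membered ring.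

## Logic of the disconnections

28 ⇒ 25 (through 27 and 26). The O–acetyl bond at C8 and the O–methyl bond at C5 are cut. This leaves a tertiary ketol with a silyl-protected C8 oxygen, so that the two oxygens stay differentiated. The forward steps must alkylate a hindered tertiary hydroxyl without base (C3 is epimerisable) and remove a hindered silyl ether without fluoride base.

25 ⇒ 23 (through 24). The C4–C5 bond is cut, opening the six-membered ring. The bicycle falls back to a cyclopentanone carrying a 2-methoxy-3-oxopropyl arm on C1, and the only stereocentre lost is C5. The forward step needs an acyl anion equivalent at C4 under conditions mild enough for an alpha-methoxy aldehyde and an alpha-aryl ketone.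

23 ⇒ 22 ⇒ 21 ⇒ 20. The aldehyde is traced to a 1,2-diol (one sacrificial carbon beyond C4), the C3–OMe bond to an epoxide opening, and the epoxide to an E-allylic alcohol. C3 is thereby set by reagent control, and the aldehyde is released last under neutral conditions. The demands are distal-carbon opening of the epoxy alcohol with inversion and an epoxidation that ignores the allyl group.

20 ⇒ 19 ⇒ 18 ⇒ 16 ⇒ 15 (through 17). The C5 carbonyl and C8 carbinol are traced to a C8 ketone conjugated with a C5=C6 bond (1,2-carbonyl transposition). Reduction, hydroxyl-directed epoxidation and benzylic epoxide-to-ketone rearrangement move the oxygen pattern and allow O8 to be silylated without a competing hydroxyl. The demands are reagent control at C8 and chemoselective epoxidation of one of three alkenes.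

15 ⇒ 13 (through 14). The C5=C6 double bond is removed. This returns to a saturated ketone whose C6 centre is the source of all relative stereochemistry; C5 is its only enolisable position.

13 ⇒ 8 + 11 (through 12). The C7–CH3 bond and the C1–C2 bond are cut. One operation creates C7 and the quaternary C1 from a flat enone. The methyl must add anti to the C6 aryl group, and the butenyl arm must enter anti to that methyl, so the allyl group has to be on the enone beforehand.

11 ⇒ 10 ⇒ 9. The four-carbon E-allylic electrophile is traced by O–Si cleavage and ester reduction to a commercial bromocrotonate.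

8 ⇒ 6 + 7, and 6 ⇒ 5. The C1–allyl bond is cut (cross-coupling of an alpha-iodoenone), then the C–I bond.

5 ⇒ 3 (through 4) ⇒ 1 + 2. The enone unsaturation is removed, then the C6–aryl bond is cut. The single catalytic asymmetric step of the route sets C6; the forward dehydrogenation must take the alpha-CH2 remote from the aryl-bearing carbon.

## Other disconnections considered

Alternative 1: Reductive Nazarov cyclisation. The cut is the C6–C7 bond, and with it the five-membered ring. Forward, a chiral Lewis acid (Sc(OTf)3 with a pybox ligand) would bind the carbonyl and the 2-methoxy group of the cross-conjugated dienone A1 and trigger conrotatory closure. Et3SiH would reduce the oxyallyl cation to give the cyclopentanone A2 with aryl and methyl trans.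
- In its favour: A1 is acyclic and quick to assemble, and the ring with its C6/C7 pair arises in one catalytic enantioselective step. C5 carries its methoxy group from the start, so neither a carbonyl transposition nor the O-methylation of a bridgehead tertiary alcohol is needed. On these two points it is better than the chosen plan.
- Against it: hydride capture must outrun proton loss. The sense of torquoselectivity with an alpha-allyl and an electron-rich beta-aryl substituent is not secured by a substrate element. A2 still lacks the quaternary C1, the C2–C4 arm with its C3 centre and the six-membered ring.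
- Comparison: A2 has two tertiary alpha-carbons (C1 and C5) that must be told apart for alkylation, and the ring closure would have to be an aldol of an alpha-methoxy enolate, not an umpolung. Both plans rest on one catalytic asymmetric step for C6/C7 (equal). Alternative 1 is probably shorter to the monocycle, but the unsolved steps after A2 make the overall step economy comparable.

Alternative 2: Transannular vinylogous aldol. The cut is the C1–C8 bond. Forward, a non-nucleophilic base would convert the cycloheptenone aldehyde A3 into its extended dienolate, whose gamma carbon (C1) would add to the formyl carbon on C5 to give the bicyclic enone A4.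
- In its favour: one step would create both rings of the bicycle, the quaternary C1 and the C8 carbinol. That is more complexity per step than the benzoin closure, which creates one ring and one stereocentre, so on this point it is better. Gamma-attack is enforced by geometry (alpha-attack would give a four-membered ring), and C5 is already etherified.
- Against it: A3 is a seven-membered ring with three contiguous centres, including a quaternary alpha-formyl alpha-methoxy ketone that cannot enolise and is open to deformylation by base. The C8 configuration depends on the formyl rotamer. C3 would still have to be set by a face-selective conjugate reduction that spares the allyl group.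
- Comparison: the chosen plan sets every centre on a rigid five-membered template with an identified neighbour or reagent. The route to A3 would very likely be longer and less controlled than the route to 23.

Alternative 3: Three-component cuprate addition with Michael–aldol annulation. The cuts are C7–CH3, C1–C2 and C4–C5. Forward, Me2CuLi would add to the methoxy enone A5. The silyl enol ether at C1 would add to 2-methoxyacrolein A6, and the C5 enolate would close on the aldehyde to give the bicyclic hydroxy ketone A7.
- In its favour: it is the most convergent plan and uses the same enantioselective entry as the chosen route. There is no carbonyl transposition and no tertiary O-methylation. In step count it is clearly better.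
- Against it: C3 would be formed by protonation of an aldehyde enol with no control element. A6 is a weak, polymerisation-prone acceptor for a tetrasubstituted enol ether that must form a quaternary centre. The aldol needs enolisation at the tertiary alpha-methoxy carbon C5 beside an enolisable aldehyde. A7 has the wrong oxidation pattern (C4 carbinol, C8 ketone), so two carbonyls flanking C5 must be told apart in a redox end-game.
- Comparison: C5 is tether-controlled in both plans (equal). The chosen plan is longer but keeps C4 and C8 differentiated from the outset and gives C3 a reagent-controlled origin.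

Key step: step 16

Remarks on the chemistry:
- Core atoms keep the labels C1–C8 of the final bicycle in all intermediates.
- In the bicycle the bridgehead C5–O bond is necessarily gauche to the C8–O bond. A vicinal silyl shift to the C5 alkoxide is therefore geometrically possible, so O8 carries a tert-butyldimethylsilyl group (less mobile than a triethylsilyl group).
- The arm on C1 is introduced as a four-carbon E-butenyl unit, so that C3 is set by reagent control and C4 is unveiled by glycol cleavage. A two-carbon ester arm would leave C3 uncontrolled.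
- Assumption: 9, the triazolium salt, the CBS catalyst and diisopropyl D-tartrate are purchased.

## Route

Step 1
Reactants: 1 cyclopent-2-en-1-one; 2 (3,4-dimethoxyphenyl)boronic acid
Product: 3 (R)-3-(3,4-dimethoxyphenyl)cyclopentan-1-one
Conditions: Rh(acac)(C2H4)2 (3 mol%), (R)-BINAP (3.3 mol%), 2 (2.5 equiv), dioxane/H2O 10:1, 100 °C
Reagents that add atoms: none
Why: Rhodium-catalysed asymmetric conjugate addition of an arylboronic acid (Hayashi–Miyaura reaction); the (R)-BINAP complex should give the R ketone, which is the C6 configuration of the target. Excess boronic acid offsets protodeboronation of the electron-rich arene.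

Step 2
Reactants: 3
Product: 5 (S)-4-(3,4-dimethoxyphenyl)cyclopent-2-en-1-one, via kinetic trimethylsilyl enol ether 4 (not isolated)
Conditions: LiN(iPr)2, Me3SiCl, THF, −78 °C; then Pd(OAc)2 (10 mol%), O2 (1 atm), DMSO, rt
Reagents that add atoms: none
Why: Saegusa–Ito dehydrogenation; kinetic deprotonation should take the alpha-CH2 remote from the aryl-bearing carbon, and beta-hydride elimination then places the double bond on that side. The stereocentre is untouched (the descriptor changes only because ring priorities change); the minor regioisomer would give the achiral 3-aryl enone, which is separable.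

Step 3
Reactants: 5
Product: 6 (S)-4-(3,4-dimethoxyphenyl)-2-iodocyclopent-2-en-1-one
Conditions: I2, pyridine/CH2Cl2 1:1, 0 °C → rt
Reagents that add atoms: iodine, II
Why: alpha-Iodination of an enone by pyridine-mediated addition–elimination; the C6 centre is not involved.

Step 4
Reactants: 6; 7 allyltributylstannane
Product: 8 (S)-2-allyl-4-(3,4-dimethoxyphenyl)cyclopent-2-en-1-one
Conditions: Pd2(dba)3 (2.5 mol%), AsPh3 (10 mol%), CuI (10 mol%), NMP, rt
Reagents that add atoms: none
Why: Stille coupling of an alpha-iodoenone with an allylstannane under ligand-accelerated conditions, mild enough to keep the skipped diene out of conjugation.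

Step 5
Reactants: 9 methyl (E)-4-bromobut-2-enoate
Product: 10 (E)-4-bromobut-2-en-1-ol
Conditions: iBu2AlH (2.2 equiv), CH2Cl2, −78 °C; Rochelle salt work-up
Reagents that add atoms: none
Why: 1,2-Reduction of an enoate to the allylic alcohol by an aluminium hydride at low temperature, which leaves the allylic bromide and the E geometry intact.

Step 6
Reactants: 10
Product: 11 (E)-[(4-bromobut-2-en-1-yl)oxy](tert-butyl)dimethylsilane
Conditions: TBSOTf, 2,6-lutidine, CH2Cl2, −78 °C
Reagents that add atoms: tert-butyldimethylsilyl trifluoromethanesulfonate, CC(C)(C)[Si](C)(C)OS(=O)(=O)C(F)(F)F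
Why: Silylation of a primary alcohol; the hindered base avoids N-alkylation by the allylic bromide.

Step 7
Reactants: 8; 11
Product: 13 (2S,3R,4S)-2-allyl-2-[(E)-4-(tert-butyldimethylsilyloxy)but-2-en-1-yl]-4-(3,4-dimethoxyphenyl)-3-methylcyclopentan-1-one, via lithium enolate 12 (not isolated)
Conditions: Me2CuLi (from CuI and MeLi), Et2O, −78 → −30 °C; then 11 (2 equiv), HMPA, THF, −30 °C → rt
Reagents that add atoms: lithium dimethylcuprate, [Li+].C[Cu-]C
Why: Cuprate conjugate addition followed by alkylation of the regiodefined enolate with an allylic bromide. Methyl adds to C7 anti to the C6 aryl group, and the bromide then enters C1 anti to the new methyl, so the allyl group ends up cis to methyl and the butenyl arm cis to aryl, as the target requires.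

Step 8
Reactants: 13
Product: 15 (4R,5S)-5-allyl-5-[(E)-4-(tert-butyldimethylsilyloxy)but-2-en-1-yl]-3-(3,4-dimethoxyphenyl)-4-methylcyclopent-2-en-1-one, via trimethylsilyl enol ether 14 (not isolated)
Conditions: LiN(iPr)2, Me3SiCl, THF, −78 °C; then Pd(OAc)2 (15 mol%), O2 (1 atm), DMSO, rt
Reagents that add atoms: none
Why: Saegusa–Ito dehydrogenation; C5 is the only enolisable position, and palladium on the face anti to the aryl group is syn to the C6 hydrogen for beta-hydride elimination. The C6 centre is given up on purpose and re-formed in step 10; C7 and C1 now carry the stereochemical information.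

Step 9
Reactants: 15
Product: 16 (1R,4R,5S)-5-allyl-5-[(E)-4-(tert-butyldimethylsilyloxy)but-2-en-1-yl]-3-(3,4-dimethoxyphenyl)-4-methylcyclopent-2-en-1-ol
Conditions: (S)-2-methyl-CBS-oxazaborolidine (0.2 equiv), catecholborane, toluene, −78 °C
Reagents that add atoms: none
Why: Corey–Bakshi–Shibata reduction of an enone with catecholborane, which does not hydroborate the alkenes at this temperature. The two arms on C1 look alike next to the carbonyl, so the substrate has little bias; with the quaternary C1 as the large flank and the vinylic C5 as the small one, the S catalyst should place the C8 hydroxyl cis to the butenyl arm.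

Step 10
Reactants: 16
Product: 18 (2S,3S,4R,5S)-3-allyl-3-[(E)-4-(tert-butyldimethylsilyloxy)but-2-en-1-yl]-5-(3,4-dimethoxyphenyl)-2-hydroxy-4-methylcyclopentan-1-one, via cis-epoxy alcohol 17 (not isolated)
Conditions: VO(acac)2 (5 mol%), t-BuOOH (1.5 equiv), CH2Cl2, 0 °C; aq. Na2S2O3 wash; then BF3·OEt2 (0.2 equiv), CH2Cl2, −78 °C
Reagents that add atoms: tert-butyl hydroperoxide, CC(C)(C)OO
Why: Hydroxyl-directed vanadium-catalysed epoxidation touches only the C5=C6 bond (the other alkenes are not allylic to a free hydroxyl) and puts the oxygen cis to the C8 hydroxyl. Lewis acid then opens the epoxide at the benzylic C6, and a 1,2-hydride shift from C5 gives the C5 ketone (Meinwald rearrangement). The hydride reaches C6 on the face opposite the departing oxygen, which leaves aryl trans to the C7 methyl, also the arrangement favoured by equilibration alpha to the new ketone.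

Step 11
Reactants: 18
Product: 19 (2S,3S,4R,5S)-3-allyl-2-(tert-butyldimethylsilyloxy)-3-[(E)-4-(tert-butyldimethylsilyloxy)but-2-en-1-yl]-5-(3,4-dimethoxyphenyl)-4-methylcyclopentan-1-one
Conditions: TBSOTf, 2,6-lutidine, CH2Cl2, −78 → 0 °C
Reagents that add atoms: tert-butyldimethylsilyl trifluoromethanesulfonate, CC(C)(C)[Si](C)(C)OS(=O)(=O)C(F)(F)F
Why: Silylation of a hindered secondary alcohol with the silyl triflate; the weak hindered base should not enolise the ketone at low temperature.

Step 12
Reactants: 19
Product: 20 (2S,3S,4R,5S)-3-allyl-2-(tert-butyldimethylsilyloxy)-5-(3,4-dimethoxyphenyl)-3-[(E)-4-hydroxybut-2-en-1-yl]-4-methylcyclopentan-1-one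
Conditions: CSA (10 mol%), MeOH/CH2Cl2 1:1, 0 °C
Reagents that add atoms: none
Why: Acid-catalysed methanolysis should remove the primary allylic silyl ether much faster than the neopentyl-type secondary one at C8 (steric differentiation of silyl ethers).

Step 13
Reactants: 20
Product: 21 (2S,3S,4R,5S)-3-allyl-2-(tert-butyldimethylsilyloxy)-5-(3,4-dimethoxyphenyl)-3-{[(2R,3R)-3-(hydroxymethyl)oxiran-2-yl]methyl}-4-methylcyclopentan-1-one
Conditions: Ti(OiPr)4 (10 mol%), diisopropyl D-(−)-tartrate (12 mol%), t-BuOOH, 4 Å molecular sieves, CH2Cl2, −20 °C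
Reagents that add atoms: tert-butyl hydroperoxide, CC(C)(C)OO
Why: Sharpless asymmetric epoxidation; only the allylic alcohol alkene reacts, and the D-tartrate should give the (2R,3R)-epoxy alcohol by reagent control, independent of the remote ring centres.

Step 14
Reactants: 21
Product: 22 (2S,3S,4R,5S)-3-allyl-2-(tert-butyldimethylsilyloxy)-3-[(2S,3R)-3,4-dihydroxy-2-methoxybutyl]-5-(3,4-dimethoxyphenyl)-4-methylcyclopentan-1-one
Conditions: Eu(OTf)3 (20 mol%), 2,6-di-tert-butyl-4-methylpyridine (20 mol%), MeOH, rt
Reagents that add atoms: methanol, CO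
Why: Chelation-controlled alcoholysis of a 2,3-epoxy alcohol at the carbon distal to the hydroxyl: the Lewis acid bound to the hydroxyl and the epoxide oxygen directs methanol to core C3 with inversion, turning the R epoxide centre into the S methoxy centre of the target. The configuration of the C4 carbinol is irrelevant because C4 becomes the aldehyde.

Step 15
Reactants: 22
Product: 23 (2S)-3-[(1S,2R,3S,5S)-1-allyl-5-(tert-butyldimethylsilyloxy)-3-(3,4-dimethoxyphenyl)-2-methyl-4-oxocyclopentyl]-2-methoxypropanal
Conditions: NaIO4, THF/pH 7 phosphate buffer, 0 °C; crude aldehyde used at once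
Reagents that add atoms: none
Why: Periodate glycol cleavage under neutral conditions releases the alpha-methoxy aldehyde and formaldehyde; no acid or base is present that could epimerise C3.

Step 16
Reactants: 23
Product: 25 1-allyl-8-(tert-butyldimethylsilyloxy)-6-(3,4-dimethoxyphenyl)-5-hydroxy-3-methoxy-7-methylbicyclo[3.2.1]octan-4-one, via hydroxy-enamine 24 (not isolated)
Conditions: 2-(pentafluorophenyl)-6,7-dihydro-5H-pyrrolo[2,1-c][1,2,4]triazol-2-ium tetrafluoroborate (20 mol%), Et3N (15 mol%), toluene (0.02 M), rt → 40 °C
Reagents that add atoms: none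
Why: The triazolium salt is deprotonated to the carbene, which adds to the aldehyde carbon C4; proton transfer gives the hydroxy-enamine 24, whose nucleophilic C4 attacks the C5 ketone, and proton transfer with loss of the carbene releases the tertiary ketol 25. The closest known reaction type is the carbene-catalysed intramolecular crossed aldehyde–ketone benzoin reaction, established for bicyclic tertiary alpha-hydroxy ketones. The six-membered ring (C1, C2, C3, C4, C5, C8) closes in a 6-exo-trig mode onto the exocyclic C5=O. The only new stereocentre, C5, is fixed by the tether: the three-carbon arm on C1 can reach C5 only across the ring face it occupies, so the hydroxyl is forced outward at the bridgehead. Chemoselectivity rests on the aldehyde being the only carbonyl able to form the acyl anion equivalent (the flanked ketone is too hindered to add the carbene productively) and on high dilution, which disfavours aldehyde–aldehyde coupling. Stereochemical integrity at C3, C6 and C8 needs ring closure to outrun enolisation; the acidic N-pentafluorophenyl precatalyst is activated by sub-stoichiometric Et3N, so little free base is present. The bulky tert-butyldimethylsilyl group at O8 is chosen because the C5 alkoxide is gauche to O8 and a smaller silyl group could shift.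

Step 17
Reactants: 25
Product: 26 1-allyl-8-(tert-butyldimethylsilyloxy)-6-(3,4-dimethoxyphenyl)-3,5-dimethoxy-7-methylbicyclo[3.2.1]octan-4-one
Conditions: MeOTf (5 equiv), 2,6-di-tert-butyl-4-methylpyridine (7 equiv), CH2Cl2, 40 °C
Reagents that add atoms: methyl trifluoromethanesulfonate, COS(=O)(=O)C(F)(F)F
Why: O-Alkylation of a hindered tertiary alcohol with a powerful methylating agent and a non-nucleophilic pyridine base; no alkoxide is formed, so C3 is not enolised and no ketol shift is induced by base.

Step 18
Reactants: 26
Product: 27 1-allyl-6-(3,4-dimethoxyphenyl)-8-hydroxy-3,5-dimethoxy-7-methylbicyclo[3.2.1]octan-4-one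
Conditions: HF·pyridine, pyridine/THF, 0 °C → rt
Reagents that add atoms: none
Why: Acidic fluoride cleavage of a silyl ether; the buffered, non-basic medium should spare the C3 centre, which basic fluoride would endanger.

Step 19
Reactants: 27
Product: 28 1-allyl-6-(3,4-dimethoxyphenyl)-3,5-dimethoxy-7-methyl-4-oxobicyclo[3.2.1]octan-8-yl acetate (CNP0344493.1)
Conditions: Ac2O, DMAP (cat.), pyridine, CH2Cl2, rt
Reagents that add atoms: acetic anhydride, CC(=O)OC(C)=O
Why: DMAP-catalysed acylation of the secondary C8 alcohol; the weak amine base should not epimerise C3.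

## Compound list

1 | cyclopent-2-en-1-one | O=C1C=CCC1 | starting material
2 | (3,4-dimethoxyphenyl)boronic acid | OB(O)c1ccc(OC)c(OC)c1 | starting material
3 | (R)-3-(3,4-dimethoxyphenyl)cyclopentan-1-one | O=C1C[C@H](c2ccc(OC)c(OC)c2)CC1 | intermediate
4 | (R)-{[4-(3,4-dimethoxyphenyl)cyclopent-1-en-1-yl]oxy}trimethylsilane (not isolated) | C[Si](C)(C)OC1=CC[C@@H](c2ccc(OC)c(OC)c2)C1 | intermediate
5 | (S)-4-(3,4-dimethoxyphenyl)cyclopent-2-en-1-one | O=C1C=C[C@@H](c2ccc(OC)c(OC)c2)C1 | intermediate
6 | (S)-4-(3,4-dimethoxyphenyl)-2-iodocyclopent-2-en-1-one | O=C1C(I)=C[C@@H](c2ccc(OC)c(OC)c2)C1 | intermediate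
7 | allyltributylstannane | C=CC[Sn](CCCC)(CCCC)CCCC | starting material
8 | (S)-2-allyl-4-(3,4-dimethoxyphenyl)cyclopent-2-en-1-one | C=CCC1=C[C@@H](c2ccc(OC)c(OC)c2)CC1=O | intermediate
9 | methyl (E)-4-bromobut-2-enoate | COC(=O)/C=C/CBr | starting material
10 | (E)-4-bromobut-2-en-1-ol | OC/C=C/CBr | intermediate
11 | (E)-[(4-bromobut-2-en-1-yl)oxy](tert-butyl)dimethylsilane | CC(C)(C)[Si](C)(C)OC/C=C/CBr | intermediate
12 | lithium (3R,4S)-2-allyl-4-(3,4-dimethoxyphenyl)-3-methylcyclopent-1-en-1-olate (not isolated) | C=CCC1=C([O-])C[C@H](c2ccc(OC)c(OC)c2)[C@H]1C.[Li+] | intermediate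
13 | (2S,3R,4S)-2-allyl-2-[(E)-4-(tert-butyldimethylsilyloxy)but-2-en-1-yl]-4-(3,4-dimethoxyphenyl)-3-methylcyclopentan-1-one | C=CC[C@]1(C/C=C/CO[Si](C)(C)C(C)(C)C)[C@H](C)[C@@H](c2ccc(OC)c(OC)c2)CC1=O | intermediate
14 | trimethylsilyl enol ether of 13 (C8–O–Si, C8=C5; not isolated) | C=CC[C@]1(C/C=C/CO[Si](C)(C)C(C)(C)C)[C@H](C)[C@@H](c2ccc(OC)c(OC)c2)C=C1O[Si](C)(C)C | intermediate
15 | (4R,5S)-5-allyl-5-[(E)-4-(tert-butyldimethylsilyloxy)but-2-en-1-yl]-3-(3,4-dimethoxyphenyl)-4-methylcyclopent-2-en-1-one | C=CC[C@]1(C/C=C/CO[Si](C)(C)C(C)(C)C)[C@H](C)C(c2ccc(OC)c(OC)c2)=CC1=O | intermediate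
16 | (1R,4R,5S)-5-allyl-5-[(E)-4-(tert-butyldimethylsilyloxy)but-2-en-1-yl]-3-(3,4-dimethoxyphenyl)-4-methylcyclopent-2-en-1-ol (hydroxyl cis to the butenyl arm) | C=CC[C@]1(C/C=C/CO[Si](C)(C)C(C)(C)C)[C@H](C)C(c2ccc(OC)c(OC)c2)=C[C@H]1O | intermediate
17 | 3-allyl-3-[(E)-4-(tert-butyldimethylsilyloxy)but-2-en-1-yl]-5-(3,4-dimethoxyphenyl)-4-methyl-6-oxabicyclo[3.1.0]hexan-2-ol (epoxide cis to hydroxyl; not isolated) | C=CC[C@]1(C/C=C/CO[Si](C)(C)C(C)(C)C)[C@H](C)[C@@]2(c3ccc(OC)c(OC)c3)O[C@H]2[C@H]1O | intermediate
18 | (2S,3S,4R,5S)-3-allyl-3-[(E)-4-(tert-butyldimethylsilyloxy)but-2-en-1-yl]-5-(3,4-dimethoxyphenyl)-2-hydroxy-4-methylcyclopentan-1-one (hydroxyl cis to butenyl arm, aryl trans to methyl) | C=CC[C@]1(C/C=C/CO[Si](C)(C)C(C)(C)C)[C@H](C)[C@@H](c2ccc(OC)c(OC)c2)C(=O)[C@H]1O | intermediate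
19 | (2S,3S,4R,5S)-3-allyl-2-(tert-butyldimethylsilyloxy)-3-[(E)-4-(tert-butyldimethylsilyloxy)but-2-en-1-yl]-5-(3,4-dimethoxyphenyl)-4-methylcyclopentan-1-one | C=CC[C@]1(C/C=C/CO[Si](C)(C)C(C)(C)C)[C@H](C)[C@@H](c2ccc(OC)c(OC)c2)C(=O)[C@H]1O[Si](C)(C)C(C)(C)C | intermediate
20 | (2S,3S,4R,5S)-3-allyl-2-(tert-butyldimethylsilyloxy)-5-(3,4-dimethoxyphenyl)-3-[(E)-4-hydroxybut-2-en-1-yl]-4-methylcyclopentan-1-one | C=CC[C@]1(C/C=C/CO)[C@H](C)[C@@H](c2ccc(OC)c(OC)c2)C(=O)[C@H]1O[Si](C)(C)C(C)(C)C | intermediate
21 | (2S,3S,4R,5S)-3-allyl-2-(tert-butyldimethylsilyloxy)-5-(3,4-dimethoxyphenyl)-3-{[(2R,3R)-3-(hydroxymethyl)oxiran-2-yl]methyl}-4-methylcyclopentan-1-one | C=CC[C@]1(C[C@H]2O[C@@H]2CO)[C@H](C)[C@@H](c2ccc(OC)c(OC)c2)C(=O)[C@H]1O[Si](C)(C)C(C)(C)C | intermediate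
22 | (2S,3S,4R,5S)-3-allyl-2-(tert-butyldimethylsilyloxy)-3-[(2S,3R)-3,4-dihydroxy-2-methoxybutyl]-5-(3,4-dimethoxyphenyl)-4-methylcyclopentan-1-one | C=CC[C@]1(C[C@H](OC)[C@H](O)CO)[C@H](C)[C@@H](c2ccc(OC)c(OC)c2)C(=O)[C@H]1O[Si](C)(C)C(C)(C)C | intermediate
23 | (2S)-3-[(1S,2R,3S,5S)-1-allyl-5-(tert-butyldimethylsilyloxy)-3-(3,4-dimethoxyphenyl)-2-methyl-4-oxocyclopentyl]-2-methoxypropanal | C=CC[C@]1(C[C@H](OC)C=O)[C@H](C)[C@@H](c2ccc(OC)c(OC)c2)C(=O)[C@H]1O[Si](C)(C)C(C)(C)C | intermediate
24 | hydroxy-enamine (Breslow intermediate) of 23: C4 as C(OH)=C of the 2-(pentafluorophenyl)pyrrolotriazolylidene (not isolated) | C=CC[C@]1(C[C@H](OC)C(O)=C2N(c3c(F)c(F)c(F)c(F)c3F)N=C3CCCN23)[C@H](C)[C@@H](c2ccc(OC)c(OC)c2)C(=O)[C@H]1O[Si](C)(C)C(C)(C)C | intermediate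
25 | 1-allyl-8-(tert-butyldimethylsilyloxy)-6-(3,4-dimethoxyphenyl)-5-hydroxy-3-methoxy-7-methylbicyclo[3.2.1]octan-4-one (core numbering; all centres as in 28) | C=CC[C@]12C[C@H](OC)C(=O)[C@](O)([C@H](c3ccc(OC)c(OC)c3)[C@H]1C)[C@H]2O[Si](C)(C)C(C)(C)C | intermediate
26 | 1-allyl-8-(tert-butyldimethylsilyloxy)-6-(3,4-dimethoxyphenyl)-3,5-dimethoxy-7-methylbicyclo[3.2.1]octan-4-one (core numbering; all centres as in 28) | C=CC[C@]12C[C@H](OC)C(=O)[C@](OC)([C@H](c3ccc(OC)c(OC)c3)[C@H]1C)[C@H]2O[Si](C)(C)C(C)(C)C | intermediate
27 | 1-allyl-6-(3,4-dimethoxyphenyl)-8-hydroxy-3,5-dimethoxy-7-methylbicyclo[3.2.1]octan-4-one (core numbering; all centres as in 28) | C=CC[C@]12C[C@H](OC)C(=O)[C@](OC)([C@H](c3ccc(OC)c(OC)c3)[C@H]1C)[C@H]2O | intermediate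
28 | 1-allyl-6-(3,4-dimethoxyphenyl)-3,5-dimethoxy-7-methyl-4-oxobicyclo[3.2.1]octan-8-yl acetate (core numbering; aryl endo, methyl exo, acetate on the side of the C2–C4 bridge, C3 methoxy toward the C6–C7 bridge) | C=CC[C@]12C[C@H](OC)C(=O)[C@](OC)([C@H](c3ccc(OC)c(OC)c3)[C@H]1C)[C@H]2OC(C)=O | target

## Step count and least certain steps

Total: 19 steps. Longest linear sequence: 17 steps (steps 1–4 and 7–19, from 1). Steps 5 and 6 are a two-step side branch to 11.

Step 16 (key step). The bulky hydroxy-enamine must add to a ketone whose reactive face is flanked by the C6 aryl group and the C8 silyloxy group, so closure may be slow. That would leave time for several processes: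
- enolisation of the aldehyde, with loss of configuration at C3;
- epimerisation at C6 followed by closure of the epimer (C6 can no longer be corrected once C5 is sp3);
- aldol closure of the C6 enolate onto the aldehyde;
- intermolecular aldehyde coupling;
- silyl transfer from O8 to the C5 alkoxide.

Fallback: set out from 23 and form the C4–C5 bond by reductive keto-aldehyde coupling with low-valent titanium (TiCl4, Zn, THF, −40 → 0 °C). This should give 1-allyl-8-(tert-butyldimethylsilyloxy)-6-(3,4-dimethoxyphenyl)-3-methoxy-7-methylbicyclo[3.2.1]octane-4,5-diol F1 (either C4 epimer serves). Oxidation of the secondary C4 carbinol (SO3·pyridine, DMSO, iPr2NEt, 0 °C) would return to the route at 25.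

Step 14. Methanol may attack the wrong epoxide carbon, or a neighbouring oxygen (the C8 silyl ether or the ketone) may take part in the opening, because the Lewis acid activates the epoxide next to a crowded ring. Fallback: set out from 21 and open the epoxide at the distal carbon with benzoic acid (Ti(OiPr)4, PhCO2H, CH2Cl2) to give the C3 benzoate diol F2. Protect the diol (2,2-dimethoxypropane, PPTS) as the acetonide benzoate F3, and remove the benzoate (K2CO3, MeOH) to the acetonide alcohol F4. Methylate without base (MeOTf, 2,6-di-tert-butyl-4-methylpyridine) to the acetonide methyl ether F5, and hydrolyse the acetonide (aq. AcOH) to come back at 22.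

Step 9. The catalyst may fail to tell the quaternary flank from the vinylic flank in the expected sense, giving poor facial selectivity at C8. Fallback: set out from 15 and epoxidise the enone nucleophilically (t-BuOOH, DBU, CH2Cl2), anti to the C7 methyl, to give 3-allyl-3-[(E)-4-(tert-butyldimethylsilyloxy)but-2-en-1-yl]-5-(3,4-dimethoxyphenyl)-4-methyl-6-oxabicyclo[3.1.0]hexan-2-one F6. Reduce the ketone from the face opposite the epoxide (NaBH4, CeCl3, MeOH, −78 °C); this should give 17, which is rearranged as in the second half of step 10 to come back at 18. C8 is then set by the substrate (through C7), not by a chiral reagent.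

Step 2. Kinetic enolisation may not discriminate well enough between the two alpha-CH2 groups, giving material loss to the achiral 3-aryl enone. Fallback: set out from 2 and add it under rhodium catalysis ([Rh(OH)(cod)]2, dioxane/H2O) to purchased (S)-4-(tert-butyldimethylsilyloxy)cyclopent-2-en-1-one F7, anti to the silyloxy group. This should give (3R,4S)-4-(tert-butyldimethylsilyloxy)-3-(3,4-dimethoxyphenyl)cyclopentan-1-one F8. Elimination of silanol (DBU, CH2Cl2, 0 °C) would come back at 5, with the stereocentre drawn from the chiral pool.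

Step 17. Alkylation of the very hindered bridgehead hydroxyl next to the bulky silyl ether may be incomplete, and long exposure may cause silyl loss or a ketol shift. Fallback (changed order of events): set out from 25 and desilylate first (HF·pyridine) to 1-allyl-6-(3,4-dimethoxyphenyl)-5,8-dihydroxy-3-methoxy-7-methylbicyclo[3.2.1]octan-4-one F9. Acetylate only the secondary hydroxyl (Ac2O, pyridine) to 1-allyl-6-(3,4-dimethoxyphenyl)-5-hydroxy-3-methoxy-7-methyl-4-oxobicyclo[3.2.1]octan-8-yl acetate F10. Methylate the tertiary hydroxyl beside the smaller acetate (MeOTf, 2,6-di-tert-butyl-4-methylpyridine) to come back at 28.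

## Further compounds

F1 | step 16 | 1-allyl-8-(tert-butyldimethylsilyloxy)-6-(3,4-dimethoxyphenyl)-3-methoxy-7-methylbicyclo[3.2.1]octane-4,5-diol (C4 configuration open) | C=CC[C@]12C[C@H](OC)C(O)[C@](O)([C@H](c3ccc(OC)c(OC)c3)[C@H]1C)[C@H]2O[Si](C)(C)C(C)(C)C
F2 | step 14 | C3 benzoate diol: 22 with benzoyloxy in place of methoxy at core C3 | C=CC[C@]1(C[C@H](OC(=O)c2ccccc2)[C@H](O)CO)[C@H](C)[C@@H](c2ccc(OC)c(OC)c2)C(=O)[C@H]1O[Si](C)(C)C(C)(C)C
F3 | step 14 | acetonide benzoate: F2 with the 1,2-diol as its isopropylidene acetal | C=CC[C@]1(C[C@H](OC(=O)c2ccccc2)[C@H]2COC(C)(C)O2)[C@H](C)[C@@H](c2ccc(OC)c(OC)c2)C(=O)[C@H]1O[Si](C)(C)C(C)(C)C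
F4 | step 14 | acetonide alcohol: F3 with free hydroxyl at core C3 | C=CC[C@]1(C[C@H](O)[C@H]2COC(C)(C)O2)[C@H](C)[C@@H](c2ccc(OC)c(OC)c2)C(=O)[C@H]1O[Si](C)(C)C(C)(C)C
F5 | step 14 | acetonide methyl ether: isopropylidene acetal of 22 | C=CC[C@]1(C[C@H](OC)[C@H]2COC(C)(C)O2)[C@H](C)[C@@H](c2ccc(OC)c(OC)c2)C(=O)[C@H]1O[Si](C)(C)C(C)(C)C
F6 | step 9 | 3-allyl-3-[(E)-4-(tert-butyldimethylsilyloxy)but-2-en-1-yl]-5-(3,4-dimethoxyphenyl)-4-methyl-6-oxabicyclo[3.1.0]hexan-2-one (epoxide trans to the C7 methyl) | C=CC[C@]1(C/C=C/CO[Si](C)(C)C(C)(C)C)[C@H](C)[C@@]2(c3ccc(OC)c(OC)c3)O[C@H]2C1=O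
F7 | step 2 | (S)-4-(tert-butyldimethylsilyloxy)cyclopent-2-en-1-one | O=C1C=C[C@@H](O[Si](C)(C)C(C)(C)C)C1
F8 | step 2 | (3R,4S)-4-(tert-butyldimethylsilyloxy)-3-(3,4-dimethoxyphenyl)cyclopentan-1-one (trans) | O=C1C[C@H](c2ccc(OC)c(OC)c2)[C@@H](O[Si](C)(C)C(C)(C)C)C1
F9 | step 17 | 1-allyl-6-(3,4-dimethoxyphenyl)-5,8-dihydroxy-3-methoxy-7-methylbicyclo[3.2.1]octan-4-one | C=CC[C@]12C[C@H](OC)C(=O)[C@](O)([C@H](c3ccc(OC)c(OC)c3)[C@H]1C)[C@H]2O
F10 | step 17 | 1-allyl-6-(3,4-dimethoxyphenyl)-5-hydroxy-3-methoxy-7-methyl-4-oxobicyclo[3.2.1]octan-8-yl acetate | C=CC[C@]12C[C@H](OC)C(=O)[C@](O)([C@H](c3ccc(OC)c(OC)c3)[C@H]1C)[C@H]2OC(C)=O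
A1 | alternative 1 | (1Z,4E)-1-(3,4-dimethoxyphenyl)-2-methoxy-4-(prop-2-en-1-yl)hexa-1,4-dien-3-one | C/C=C(\CC=C)C(=O)/C(OC)=C/c1ccc(OC)c(OC)c1
A2 | alternative 1 | 2-allyl-4-(3,4-dimethoxyphenyl)-5-methoxy-3-methylcyclopentan-1-one | C=CC[C@H]1[C@H](C)[C@@H](c2ccc(OC)c(OC)c2)[C@H](OC)C1=O
A3 | alternative 2 | 4-allyl-2-(3,4-dimethoxyphenyl)-1,6-dimethoxy-3-methyl-7-oxocyclohept-5-ene-1-carbaldehyde (allyl-bearing centre open) | O=C[C@]1(OC)C(=O)C(OC)=CC(CC=C)[C@H](C)[C@H]1c1ccc(OC)c(OC)c1
A4 | alternative 2 | 1-allyl-6-(3,4-dimethoxyphenyl)-8-hydroxy-3,5-dimethoxy-7-methylbicyclo[3.2.1]oct-2-en-4-one | C=CC[C@]12C=C(OC)C(=O)[C@](OC)([C@H](c3ccc(OC)c(OC)c3)[C@H]1C)[C@H]2O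
A5 | alternative 3 | trans-2-allyl-4-(3,4-dimethoxyphenyl)-5-methoxycyclopent-2-en-1-one | C=CCC1=C[C@@H](c2ccc(OC)c(OC)c2)[C@H](OC)C1=O
A6 | alternative 3 | 2-methoxyprop-2-enal (2-methoxyacrolein) | C=C(OC)C=O
A7 | alternative 3 | 1-allyl-6-(3,4-dimethoxyphenyl)-4-hydroxy-3,5-dimethoxy-7-methylbicyclo[3.2.1]octan-8-one | C=CC[C@]12C[C@H](OC)[C@@H](O)[C@](OC)([C@H](c3ccc(OC)c(OC)c3)[C@H]1C)C2=O
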